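**Retrosynthetic overview**
- The C2–aryl bond is made last: a catalyst-controlled Rh 1,4-addition of the bought B-ring boronic acid to a 7-O-protected chromone sets C2 (S).
- The chromone bicycle is made in one pot from two acyclic pieces: a lavandulylmalonyl dichloride (C7–C8–C8a) and an amino-siloxy-methoxy triene (C2–C6). The A ring closes first ([3+3] C-acylation, then 6π-electrocyclisation of a dienylketene); the pyranone ring closes second (phenol onto the aminoenone).
- The triene comes from 4-methoxypent-3-en-2-one, so the 5-OMe arrives as the enol ether and is differentiated from 7-OH from the start.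
- The malonyl piece comes from (S)-lavandulol by Mitsunobu C-alkylation; the side-chain stereocentre comes from an Evans deconjugative α-prenylation of an N-senecioyl oxazolidinone.

Assumption: commercial 4-methoxypent-3-en-2-one is taken as the E isomer, and the facial sense of the Rh catalyst in step 10 is assigned by analogy with cyclic enones ((S)-biaryl bisphosphine gives 2S); if a model chromone shows the opposite, the (R)-ligand is used.

**Route**

Step 1
Reactants: 1 (4S)-4-benzyl-1,3-oxazolidin-2-one; 2 3-methylbut-2-enoyl chloride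
Product: 3 (4S)-4-benzyl-3-(3-methylbut-2-enoyl)-1,3-oxazolidin-2-one
Conditions: n-BuLi, THF, −78 °C; then 2, −78 → 0 °C
Reagents that add atoms: none
Why: N-acylation of the lithiated oxazolidinone by the acid chloride (standard loading of an Evans auxiliary); no new stereocentre, and C4 of the auxiliary is untouched.

Step 2
Reactants: 3 (4S)-4-benzyl-3-(3-methylbut-2-enoyl)-1,3-oxazolidin-2-one; 4 1-bromo-3-methylbut-2-ene (prenyl bromide)
Product: 5 (4S)-4-benzyl-3-[(2S)-5-methyl-2-(prop-1-en-2-yl)hex-4-enoyl]-1,3-oxazolidin-2-one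
Conditions: NaHMDS, THF, −78 °C; 4 (3 equiv), −78 → −40 °C
Reagents that add atoms: none
Why: Evans asymmetric alkylation in its deconjugative form: γ-deprotonation of the s-cis enoyl imide gives the chelated (Z)-dienolate, which is prenylated at Cα on the face opposite the benzyl group, creating the (2S) acyl centre (the later side-chain centre of the target) and the isopropenyl group together.

Step 3
Reactants: 5 (4S)-4-benzyl-3-[(2S)-5-methyl-2-(prop-1-en-2-yl)hex-4-enoyl]-1,3-oxazolidin-2-one
Product: 6 (2S)-5-methyl-2-(prop-1-en-2-yl)hex-4-en-1-ol [(S)-lavandulol]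
Conditions: LiBH4, H2O (1 equiv), Et2O, 0 °C
Reagents that add atoms: none
Why: Reductive cleavage of the exocyclic imide carbonyl by LiBH4 releases the primary alcohol and the auxiliary under non-basic conditions, so the α-centre is not epimerised and the isolated alkenes are untouched.

Step 4
Reactants: 6 (2S)-5-methyl-2-(prop-1-en-2-yl)hex-4-en-1-ol; 7 bis(2,2,2-trifluoroethyl) propanedioate
Product: 8 bis(2,2,2-trifluoroethyl) 2-[(2R)-5-methyl-2-(prop-1-en-2-yl)hex-4-en-1-yl]propanedioate
Conditions: PPh3, DIAD, 7 (2 equiv), toluene, 0 → 23 °C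
Reagents that add atoms: none
Why: Mitsunobu C-alkylation: the acidic trifluoroethyl malonate is alkylated by SN2 at the primary CH2 of the activated alcohol; the stereocentre is one carbon away and is not involved (its descriptor becomes R only through a CIP priority change).

Step 5
Reactants: 8 bis(2,2,2-trifluoroethyl) 2-[(2R)-5-methyl-2-(prop-1-en-2-yl)hex-4-en-1-yl]propanedioate
Product: 9 2-[(2R)-5-methyl-2-(prop-1-en-2-yl)hex-4-en-1-yl]propanedioic acid
Conditions: LiOH·H2O, THF/H2O, 0 → 23 °C; then 1 M HCl, 0 °C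
Reagents that add atoms: lithium hydroxide (aqueous), [Li+].[OH-]
Why: Saponification of the activated trifluoroethyl esters and cold acidification give the monosubstituted malonic acid, which does not decarboxylate at these temperatures; alkenes and stereocentre are inert.

Step 6
Reactants: 10 (3E)-4-methoxypent-3-en-2-one; 11 methyl formate
Product: 13 (1E,4E)-1-(dimethylamino)-5-methoxyhexa-1,4-dien-3-one, via lithium formyl enolate 12 (not isolated)
Conditions: LDA, THF, −78 °C; 11, −78 → 0 °C; then Me2NH·HCl (1.0 equiv), MeOH, 0 °C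
Reagents that add atoms: dimethylamine hydrochloride, CNC.Cl
Why: Kinetic α′-deprotonation of the vinylogous ester and crossed Claisen formylation give the chelated formyl enolate, whose aldehyde carbon condenses with the buffered amine to the vinylogous amide faster than the β-methoxy enone exchanges (methyl formate and MeOH make any alkoxide exchange degenerate).

Step 7
Reactants: 13 (1E,4E)-1-(dimethylamino)-5-methoxyhexa-1,4-dien-3-one
Product: 14 (1E,3Z)-5-methoxy-N,N-dimethyl-3-(trimethylsilyloxy)hexa-1,3,5-trien-1-amine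
Conditions: LDA, THF, −78 °C; TMSCl, −78 → 0 °C; concentrate, pentane, filter
Reagents that add atoms: chlorotrimethylsilane, C[Si](C)(C)Cl
Why: The only acidic C–H left is the C-6 methyl (vinylogous to the carbonyl), so LDA gives the extended enolate, which is O-silylated to a cross-conjugated Rawal/Brassard-type siloxy triene (silyl dienol ether formation); the 3-geometry is not carried into the product.

Step 8
Reactants: 9 2-[(2R)-5-methyl-2-(prop-1-en-2-yl)hex-4-en-1-yl]propanedioic acid; 14 (1E,3Z)-5-methoxy-N,N-dimethyl-3-(trimethylsilyloxy)hexa-1,3,5-trien-1-amine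
Product: 18 7-hydroxy-5-methoxy-8-[(2R)-5-methyl-2-(prop-1-en-2-yl)hex-4-en-1-yl]-4H-chromen-4-one, via malonyl dichloride 15 (not isolated), via dienylketene 16 (not isolated), via hydroxyaryl enaminone 17 (not isolated)
Conditions: 9, Ghosez's reagent (1-chloro-N,N,2-trimethylprop-1-en-1-amine, 2.1 equiv), CH2Cl2, 0 → 23 °C; then 14, −78 °C; Et3N (1.1 equiv), −78 → 23 °C; then 2 M aq. HCl, THF, 23 °C
Reagents that add atoms: none
Why: Proposed new method: one COCl of the symmetric bis-acid chloride acylates triene 14 at its terminal C-6 (the site that leaves a cation stabilised by OMe, OSi and N, as Brassard-, Chan- and Rawal-type siloxydienes are C-acylated at the terminus); Et3N then removes HCl from the acidic C–H between ketone and COCl to give an acylketene whose enol form 16 is a dienylketene that closes by 6π-electrocyclisation (the ring-forming event of the Danheiser benzannulation; overall an Effenberger-type [3+3] cyclisation of an enol ether with a malonyl dichloride) and tautomerises to phenol 17; aqueous HCl finally makes the new ortho-OH displace Me2NH from the β-aminoenone (the standard enaminone route to chromones); the usual competing lactonisation to a 2-pyranone is blocked because O-5 is methylated, the symmetry of the malonyl unit fixes OMe at C5, OH at C7 and the side chain at C8, and no stereocentre is formed or endangered (the side-chain centre is β to the malonyl carbon).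

Step 9
Reactants: 18 7-hydroxy-5-methoxy-8-[(2R)-5-methyl-2-(prop-1-en-2-yl)hex-4-en-1-yl]-4H-chromen-4-one
Product: 19 5-methoxy-7-(methoxymethoxy)-8-[(2R)-5-methyl-2-(prop-1-en-2-yl)hex-4-en-1-yl]-4H-chromen-4-one
Conditions: MOMCl, iPr2NEt, CH2Cl2, 0 → 23 °C
Reagents that add atoms: chloromethyl methyl ether, COCCl
Why: Alkylation of the acidic 7-OH (the only OH) as its MOM ether, so that no phenoxide deactivates the chromone or protonates the Rh–aryl species in the next step.

Step 10
Reactants: 19 5-methoxy-7-(methoxymethoxy)-8-[(2R)-5-methyl-2-(prop-1-en-2-yl)hex-4-en-1-yl]-4H-chromen-4-one; 20 [2-(methoxymethoxy)phenyl]boronic acid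
Product: 21 (2S)-5-methoxy-7-(methoxymethoxy)-2-[2-(methoxymethoxy)phenyl]-8-[(2R)-5-methyl-2-(prop-1-en-2-yl)hex-4-en-1-yl]-2,3-dihydro-4H-chromen-4-one
Conditions: [Rh(OH)(cod)]2 (3 mol %), (S)-MeO-F12-BIPHEP (6.5 mol %), 20 (3 equiv), toluene/H2O 10:1, 30 °C
Reagents that add atoms: none
Why: Rh(I)-catalysed asymmetric 1,4-addition (Hayashi–Miyaura) of the arylboronic acid to the chromone: the electron-poor (S)-bisphosphine–Rh–aryl inserts C2=C3 from one enantioface and sets C2 (S) under catalyst control (the remote side-chain centre does not interfere), and the base-free medium prevents retro-oxa-Michael racemisation.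

Step 11
Reactants: 21 (2S)-5-methoxy-7-(methoxymethoxy)-2-[2-(methoxymethoxy)phenyl]-8-[(2R)-5-methyl-2-(prop-1-en-2-yl)hex-4-en-1-yl]-2,3-dihydro-4H-chromen-4-one
Product: 22 Kushenol R, (2S)-7-hydroxy-2-(2-hydroxyphenyl)-5-methoxy-8-[(2R)-5-methyl-2-(prop-1-en-2-yl)hex-4-en-1-yl]-2,3-dihydro-4H-chromen-4-one
Conditions: 3 M aq. HCl, MeOH, 40 °C
Reagents that add atoms: none
Why: Acid-catalysed acetal exchange removes both MOM ethers under the mild conditions used for prenylated phenols; the flavanone C2 centre is configurationally stable in acid and the side-chain centre is not touched.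

**Compound list**
1 | (4S)-4-benzyl-1,3-oxazolidin-2-one | O=C1N[C@@H](Cc2ccccc2)CO1 | starting material
2 | 3-methylbut-2-enoyl chloride | CC(C)=CC(=O)Cl | starting material
3 | (4S)-4-benzyl-3-(3-methylbut-2-enoyl)-1,3-oxazolidin-2-one | CC(C)=CC(=O)N1[C@@H](Cc2ccccc2)COC1=O | intermediate
4 | 1-bromo-3-methylbut-2-ene | CC(C)=CCBr | starting material
5 | (4S)-4-benzyl-3-[(2S)-5-methyl-2-(prop-1-en-2-yl)hex-4-enoyl]-1,3-oxazolidin-2-one | C=C(C)[C@H](CC=C(C)C)C(=O)N1[C@@H](Cc2ccccc2)COC1=O | intermediate
6 | (2S)-5-methyl-2-(prop-1-en-2-yl)hex-4-en-1-ol | C=C(C)[C@H](CC=C(C)C)CO | intermediate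
7 | bis(2,2,2-trifluoroethyl) propanedioate | O=C(CC(=O)OCC(F)(F)F)OCC(F)(F)F | starting material
8 | bis(2,2,2-trifluoroethyl) 2-[(2R)-5-methyl-2-(prop-1-en-2-yl)hex-4-en-1-yl]propanedioate | C=C(C)[C@H](CC=C(C)C)CC(C(=O)OCC(F)(F)F)C(=O)OCC(F)(F)F | intermediate
9 | 2-[(2R)-5-methyl-2-(prop-1-en-2-yl)hex-4-en-1-yl]propanedioic acid | C=C(C)[C@H](CC=C(C)C)CC(C(=O)O)C(=O)O | intermediate
10 | (3E)-4-methoxypent-3-en-2-one | CC(=O)/C=C(\C)OC | starting material
11 | methyl formate | COC=O | starting material
12 | lithium (1Z,4E)-5-methoxy-3-oxohexa-1,4-dien-1-olate | [Li+].[O-]/C=C\C(=O)/C=C(\C)OC | intermediate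
13 | (1E,4E)-1-(dimethylamino)-5-methoxyhexa-1,4-dien-3-one | CN(C)/C=C/C(=O)/C=C(\C)OC | intermediate
14 | (1E,3Z)-5-methoxy-N,N-dimethyl-3-(trimethylsilyloxy)hexa-1,3,5-trien-1-amine | CN(C)/C=C/C(O[Si](C)(C)C)=C/C(OC)=C | intermediate
15 | 2-[(2R)-5-methyl-2-(prop-1-en-2-yl)hex-4-en-1-yl]propanedioyl dichloride | C=C(C)[C@H](CC=C(C)C)CC(C(=O)Cl)C(=O)Cl | intermediate
16 | (1E,4E,6E)-1-(dimethylamino)-7-hydroxy-5-methoxy-8-[(2R)-5-methyl-2-(prop-1-en-2-yl)hex-4-en-1-yl]nona-1,4,6,8-tetraene-3,9-dione | C=C(C)[C@H](CC=C(C)C)CC(=C=O)/C(O)=C\C(OC)=C/C(=O)/C=C/N(C)C | intermediate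
17 | (2E)-1-{2,4-dihydroxy-6-methoxy-3-[(2R)-5-methyl-2-(prop-1-en-2-yl)hex-4-en-1-yl]phenyl}-3-(dimethylamino)prop-2-en-1-one | C=C(C)[C@H](CC=C(C)C)Cc1c(O)cc(OC)c(C(=O)/C=C/N(C)C)c1O | intermediate
18 | 7-hydroxy-5-methoxy-8-[(2R)-5-methyl-2-(prop-1-en-2-yl)hex-4-en-1-yl]-4H-chromen-4-one | C=C(C)[C@H](CC=C(C)C)Cc1c(O)cc(OC)c2c1occc2=O | intermediate
19 | 5-methoxy-7-(methoxymethoxy)-8-[(2R)-5-methyl-2-(prop-1-en-2-yl)hex-4-en-1-yl]-4H-chromen-4-one | C=C(C)[C@H](CC=C(C)C)Cc1c(OCOC)cc(OC)c2c1occc2=O | intermediate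
20 | [2-(methoxymethoxy)phenyl]boronic acid | COCOc1ccccc1B(O)O | starting material
21 | (2S)-5-methoxy-7-(methoxymethoxy)-2-[2-(methoxymethoxy)phenyl]-8-[(2R)-5-methyl-2-(prop-1-en-2-yl)hex-4-en-1-yl]-2,3-dihydro-4H-chromen-4-one | C=C(C)[C@H](CC=C(C)C)Cc1c(OCOC)cc(OC)c2c1O[C@H](c1ccccc1OCOC)CC2=O | intermediate
22 | Kushenol R, (2S)-7-hydroxy-2-(2-hydroxyphenyl)-5-methoxy-8-[(2R)-5-methyl-2-(prop-1-en-2-yl)hex-4-en-1-yl]-2,3-dihydro-4H-chromen-4-one | C=C(C)[C@H](CC=C(C)C)Cc1c(O)cc(OC)c2c1O[C@H](c1ccccc1O)CC2=O | target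

**Step count**
Total: 11 steps. Longest linear sequence: 9 steps (1, 2, 3, 4, 5, 8, 9, 10, 11); the triene branch (6, 7) joins at step 8.

**Steps most likely to fail, with fallbacks**

Step 8 is the least precedented step. The risks are acylation of 14 at the wrong carbon or at oxygen, and oligomerisation of the bis-acid chloride. The fallback sets out from 8 and 14 and comes back at 18. It decouples the first acylation from the ring closures and generates the ketene from an ester instead of an acid chloride. Half-saponification of 8 with one equivalent of LiOH gives 2-[(2R)-5-methyl-2-(prop-1-en-2-yl)hex-4-en-1-yl]-3-oxo-3-(2,2,2-trifluoroethoxy)propanoic acid F1 (both epimers at the malonyl carbon). Its acid chloride (Ghosez's reagent) acylates 14 at C-6 at −78 °C to give the isolable open-chain keto ester 2,2,2-trifluoroethyl (5E,8E)-9-(dimethylamino)-5-methoxy-2-[(2R)-5-methyl-2-(prop-1-en-2-yl)hex-4-en-1-yl]-3,7-dioxonona-5,8-dienoate F2. Purified F2 is then warmed with DBU in toluene, so that the activated β-keto ester loses trifluoroethanol to the acylketene (as β-keto esters and dioxinones do). The same electrocyclisation, aromatisation and, after aqueous HCl, pyranone closure then give 18, with both rings still formed in that one operation.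

Step 10 may be slow or unselective, because the boronic acid is ortho-substituted and the chromone is electron-rich and hindered. The fallback sets out from 19 and comes back at 21. It replaces catalyst-controlled addition by a non-selective addition followed by kinetic resolution. Addition of 20 with ligand-free [Rh(OH)(cod)]2 gives 21 together with its C2 epimer, (2R)-5-methoxy-7-(methoxymethoxy)-2-[2-(methoxymethoxy)phenyl]-8-[(2R)-5-methyl-2-(prop-1-en-2-yl)hex-4-en-1-yl]-2,3-dihydro-4H-chromen-4-one F3. Noyori asymmetric transfer hydrogenation of the mixture [RuCl(p-cymene)((R,R)-TsDPEN), HCO2H/Et3N] reduces only the matched 2R epimer, to the cis alcohol (2R,4R)-5-methoxy-7-(methoxymethoxy)-2-[2-(methoxymethoxy)phenyl]-8-[(2R)-5-methyl-2-(prop-1-en-2-yl)hex-4-en-1-yl]-3,4-dihydro-2H-chromen-4-ol F4. Ketone 21 is left untouched and is separated from F4 by chromatography (at most half of the material).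

Step 4 may give a low yield, because the Mitsunobu displacement is at a β-branched primary carbon. The fallback sets out from 6 and comes back at 9. It uses a classical malonic ester synthesis through the halide. Appel iodination (I2, PPh3, imidazole) gives (3S)-3-(iodomethyl)-2,6-dimethylhepta-1,5-diene F5. Alkylation of sodium dimethyl malonate (NaH, DMF, 60 °C) gives dimethyl 2-[(2R)-5-methyl-2-(prop-1-en-2-yl)hex-4-en-1-yl]propanedioate F6. Saponification (KOH, aqueous MeOH, cold acidification) gives 9. This costs one extra step.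

**Further compounds**
F1 | step 8 | 2-[(2R)-5-methyl-2-(prop-1-en-2-yl)hex-4-en-1-yl]-3-oxo-3-(2,2,2-trifluoroethoxy)propanoic acid | C=C(C)[C@H](CC=C(C)C)CC(C(=O)O)C(=O)OCC(F)(F)F
F2 | step 8 | 2,2,2-trifluoroethyl (5E,8E)-9-(dimethylamino)-5-methoxy-2-[(2R)-5-methyl-2-(prop-1-en-2-yl)hex-4-en-1-yl]-3,7-dioxonona-5,8-dienoate | C=C(C)[C@H](CC=C(C)C)CC(C(=O)OCC(F)(F)F)C(=O)C\C(OC)=C/C(=O)/C=C/N(C)C
F3 | step 10 | (2R)-5-methoxy-7-(methoxymethoxy)-2-[2-(methoxymethoxy)phenyl]-8-[(2R)-5-methyl-2-(prop-1-en-2-yl)hex-4-en-1-yl]-2,3-dihydro-4H-chromen-4-one | C=C(C)[C@H](CC=C(C)C)Cc1c(OCOC)cc(OC)c2c1O[C@@H](c1ccccc1OCOC)CC2=O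
F4 | step 10 | (2R,4R)-5-methoxy-7-(methoxymethoxy)-2-[2-(methoxymethoxy)phenyl]-8-[(2R)-5-methyl-2-(prop-1-en-2-yl)hex-4-en-1-yl]-3,4-dihydro-2H-chromen-4-ol | C=C(C)[C@H](CC=C(C)C)Cc1c(OCOC)cc(OC)c2c1O[C@@H](c1ccccc1OCOC)C[C@H]2O
F5 | step 4 | (3S)-3-(iodomethyl)-2,6-dimethylhepta-1,5-diene | C=C(C)[C@H](CC=C(C)C)CI
F6 | step 4 | dimethyl 2-[(2R)-5-methyl-2-(prop-1-en-2-yl)hex-4-en-1-yl]propanedioate | C=C(C)[C@H](CC=C(C)C)CC(C(=O)OC)C(=O)OC
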